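Assumption: compounds 1 and 2 are bought as catalogue items, and the locants C1–C17 used below are those of the eunicellane (briarellin) skeleton of the target (C1/C10 ring fusion, C2–O–C9 tetrahydrofuran, C3–O–C17 oxepane, C4 ester, C6 carbinol, C7 exo-methylene, C11 carbinol, C14–C15 side arm).

**Retrosynthetic overview**
1. Oxonane last: C6–C7 by intramolecular Nozaki–Hiyama–Kishi reaction of a 2-iodoallyl/aldehyde pair.
2. Tetrahydrofuran plus C11–OH: hydrative Prins cyclisation of the C2 alcohol with 3-iodobut-3-enal onto the C10=C11 alkene (C9–C10 and C11–O formed together).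
3. Oxepane, the key C–O bond (C17–O): photoredox anti-Markovnikov hydroetherification of the carvone isopropenyl group by the C3 tertiary alcohol, which also sets C15 (new method).
4. C4–O by invertive opening of a threo epoxy alcohol with octanoic acid; C1–C2 by aldol of (R)-carvone with a (Z)-enal; the enone is transposed to C10=C11 through its tosylhydrazone.
5. Ring order: cyclohexane (carvone) → oxepane → tetrahydrofuran → oxonane.

**Route**

Step 1
Reactants: 1 3-[(tert-butyldimethylsilyl)oxy]propanal; 2 methyl 2-[bis(2,2,2-trifluoroethoxy)phosphoryl]propanoate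
Product: 3 methyl (2Z)-5-[(tert-butyldimethylsilyl)oxy]-2-methylpent-2-enoate
Conditions: KHMDS, 18-crown-6, THF, −78 °C
Reagents that add atoms: none
Why: Still–Gennari olefination; the electron-poor phosphonate with a dissociated potassium counter-ion eliminates under kinetic control to the (Z)-trisubstituted enoate.

Step 2
Reactants: 3 methyl (2Z)-5-[(tert-butyldimethylsilyl)oxy]-2-methylpent-2-enoate
Product: 4 (2Z)-5-[(tert-butyldimethylsilyl)oxy]-2-methylpent-2-en-1-ol
Conditions: DIBAL-H (2.2 equiv), CH2Cl2, −78 °C; Rochelle salt work-up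
Reagents that add atoms: none
Why: DIBAL 1,2-reduction of an enoate to the allylic alcohol leaves the alkene geometry and the silyl ether untouched.

Step 3
Reactants: 4 (2Z)-5-[(tert-butyldimethylsilyl)oxy]-2-methylpent-2-en-1-ol
Product: 5 (2Z)-5-[(tert-butyldimethylsilyl)oxy]-2-methylpent-2-enal
Conditions: Dess–Martin periodinane, pyridine, CH2Cl2, 0 °C; used at once
Reagents that add atoms: none
Why: Dess–Martin oxidation under buffered, cold conditions gives the (Z)-enal without Z→E isomerisation.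

Step 4
Reactants: 6 but-3-yn-1-ol
Product: 7 3-iodobut-3-en-1-ol
Conditions: NaI, TMSCl, H2O, MeCN, rt
Reagents that add atoms: sodium iodide, [Na+].[I-]
Why: Markovnikov hydroiodination of a terminal alkyne by HI generated in situ gives the 2-iodo-1-alkene.

Step 5
Reactants: 7 3-iodobut-3-en-1-ol
Product: 8 3-iodobut-3-enal
Conditions: Dess–Martin periodinane, CH2Cl2, 0 °C; used crude
Reagents that add atoms: none
Why: Dess–Martin oxidation is mild enough to deliver the sensitive β,γ-unsaturated aldehyde without conjugation.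

Step 6
Reactants: 9 (R)-(−)-carvone; 5 (2Z)-5-[(tert-butyldimethylsilyl)oxy]-2-methylpent-2-enal
Product: 11 (5R,6R)-6-[(1S,2Z)-5-(tert-butyldimethylsilyloxy)-1-hydroxy-2-methylpent-2-en-1-yl]-2-methyl-5-(prop-1-en-2-yl)cyclohex-2-en-1-one, via kinetic lithium dienolate of carvone 10 (not isolated)
Conditions: LDA, THF, −78 °C; then 5, −78 °C; AcOH quench at −78 °C
Reagents that add atoms: none
Why: Directed aldol addition; kinetic α′-deprotonation gives the cross-conjugated enolate, which reacts anti to the isopropenyl group (C1 trans to C14) through a Zimmerman–Traxler chair of the cyclic (E)-enolate to give the anti aldol (C2 S).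

Step 7
Reactants: 11 aldol adduct (5R,6R,1′S,2′Z)
Product: 12 (5R,6R)-6-[(S)-{(2R,3S)-3-[2-(tert-butyldimethylsilyloxy)ethyl]-2-methyloxiran-2-yl}(hydroxy)methyl]-2-methyl-5-(prop-1-en-2-yl)cyclohex-2-en-1-one
Conditions: mCPBA (1.05 equiv), CH2Cl2, −20 → 0 °C
Reagents that add atoms: mCPBA, OOC(=O)c1cccc(Cl)c1
Why: Henbest-type hydroxyl-directed peracid epoxidation; A(1,3) strain in the (Z)-trisubstituted allylic alcohol fixes the reactive conformer so the threo epoxy alcohol forms (sets C3), and the trisubstituted alkene reacts faster than the isopropenyl group while the enone is inert.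

Step 8
Reactants: 12 threo epoxy alcohol; 13 octanoic acid
Product: 14 (3R,4R,5S)-1-(tert-butyldimethylsilyloxy)-4,5-dihydroxy-4-methyl-5-[(1R,6R)-3-methyl-2-oxo-6-(prop-1-en-2-yl)cyclohex-3-en-1-yl]pentan-3-yl octanoate
Conditions: octanoic acid (3 equiv), Ti(OiPr)4 (1.5 equiv), CH2Cl2, 0 °C → rt; aqueous tartaric acid work-up
Reagents that add atoms: none
Why: Titanium-mediated (Sharpless-type) opening of a 2,3-epoxy alcohol by a carboxylic acid occurs at the distal, less substituted carbon with inversion, which installs the octanoate and sets C4 (R) while freeing the C3 tertiary alcohol.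

Step 9
Reactants: 14 diol octanoate
Product: 15 (3R,4S,5S)-1-(tert-butyldimethylsilyloxy)-4-hydroxy-4-methyl-5-[(1R,6R)-3-methyl-2-oxo-6-(prop-1-en-2-yl)cyclohex-3-en-1-yl]-5-(triethylsilyloxy)pentan-3-yl octanoate
Conditions: TESCl, imidazole, DMAP (cat.), CH2Cl2, 0 °C
Reagents that add atoms: chlorotriethylsilane, CC[Si](Cl)(CC)CC
Why: Silylation is selective for the secondary C2–OH over the tertiary C3–OH, blocking the hydroxyl that would otherwise close a six-membered ether in step 10.

Step 10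
Reactants: 15 C2-triethylsilyl ether with free C3–OH and isopropenyl group
Product: 16 oxepane enone (C3–O–C17 closed; 1R,2S,3S,4R,14S,15R)
Conditions: 3,6-di-tert-butyl-9-mesityl-10-phenylacridinium BF4 (5 mol%), PhSSPh (10 mol%), 2,6-lutidine (20 mol%), DCE/HFIP 9:1 (0.02 M), 450 nm LEDs, 25 °C
Reagents that add atoms: none
Why: Proposed new method: the excited acridinium (assisted by HFIP) oxidises the isopropenyl group, the only electron-rich alkene present, to its radical cation; the only free hydroxyl (C3–OH) adds 7-endo to the terminal carbon C17 to give the tertiary C15 radical, which takes hydrogen from thiophenol on the face opposite the cyclohexenone C13 methylene to set C15 (R), and the thiyl radical is reduced by the acridine radical to close the cycle; the closest known reaction is acridinium-photoredox/HAT anti-Markovnikov hydroetherification of alkenols, shown for trisubstituted and styrenyl alkenes forming five- and six-membered ethers but not for an unactivated 1,1-disubstituted alkene, a tertiary alcohol and an oxepane with control of the new stereocentre.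

Step 11
Reactants: 16 oxepane enone
Product: 17 tosylhydrazone of 16 (C10=N–NHTs)
Conditions: TsNHNH2, THF/EtOH, 4 Å MS, 50 °C
Reagents that add atoms: p-toluenesulfonyl hydrazide, Cc1ccc(cc1)S(=O)(=O)NN
Why: Condensation of the enone carbonyl with tosylhydrazide is neutral enough for both silyl ethers and the ester.

Step 12
Reactants: 17 tosylhydrazone
Product: 19 transposed alkene (C10=C11, C12 H2; 1S,2S,3S,4R,14S,15R), via allylic diazene 18 (not isolated)
Conditions: catecholborane, CHCl3, 0 °C; then NaOAc·3H2O, 65 °C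
Reagents that add atoms: none
Why: Kabalka-type reduction of an α,β-unsaturated tosylhydrazone; hydride adds to C10, sulfinate loss gives the allylic diazene, and retro-ene loss of N2 delivers hydrogen to C12 and moves the alkene to C10=C11 without touching C1.

Step 13
Reactants: 19 transposed alkene; 8 3-iodobut-3-enal
Product: 21 6,7-seco tricyclic iodo diol (tetrahydrofuran closed, C11–OH, C6–OH; 1S,2S,3S,4R,9S,10R,11S,14S,15R), via desilylated diol 20 (not isolated)
Conditions: 8 (1.5 equiv), Sc(OTf)3 (20 mol%), H2O (5 equiv), MeNO2, 0 °C → rt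
Reagents that add atoms: water, O
Why: Hydrative Prins cyclisation, as in the acid-catalysed condensation of isopulegol with aldehydes to tertiary chromenols; the hydrated Lewis acid cleaves both silyl ethers, the C2 alcohol and 8 form the (E)-oxocarbenium ion, C10 attacks on the tether face (cis ring fusion, C10 R) with the 2-iodoallyl group on the convex face (C9 S), and water captures the C11 cation axially, anti to the new C9–C10 bond (C11 S).

Step 14
Reactants: 21 iodo diol
Product: 22 6,7-seco iodo aldehyde (C6 = CHO)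
Conditions: Dess–Martin periodinane, CH2Cl2, 0 °C → rt; used directly
Reagents that add atoms: none
Why: Dess–Martin oxidation converts the primary alcohol while the tertiary C11–OH cannot react, and the neutral conditions avoid β-elimination of the octanoate.

Step 15
Reactants: 22 iodo aldehyde
Product: 23 target CNP0398453.2
Conditions: CrCl2 (10 equiv), NiCl2 (0.1 equiv), DMSO (0.005 M), rt
Reagents that add atoms: none
Why: Intramolecular Nozaki–Hiyama–Kishi reaction; the alkenylchromium adds to the aldehyde to close the oxonane, and addition from the outer face of the folded ring is expected to give the (6R) allylic alcohol while ester, ethers and tertiary alcohol are tolerated.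

**Compound list**
1 | 3-[(tert-butyldimethylsilyl)oxy]propanal | O=CCCO[Si](C)(C)C(C)(C)C | starting material
2 | methyl 2-[bis(2,2,2-trifluoroethoxy)phosphoryl]propanoate | COC(=O)C(C)P(=O)(OCC(F)(F)F)OCC(F)(F)F | starting material
3 | methyl (2Z)-5-[(tert-butyldimethylsilyl)oxy]-2-methylpent-2-enoate | COC(=O)/C(C)=C\CCO[Si](C)(C)C(C)(C)C | intermediate
4 | (2Z)-5-[(tert-butyldimethylsilyl)oxy]-2-methylpent-2-en-1-ol | OC/C(C)=C\CCO[Si](C)(C)C(C)(C)C | intermediate
5 | (2Z)-5-[(tert-butyldimethylsilyl)oxy]-2-methylpent-2-enal | O=C/C(C)=C\CCO[Si](C)(C)C(C)(C)C | intermediate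
6 | but-3-yn-1-ol | C#CCCO | starting material
7 | 3-iodobut-3-en-1-ol | C=C(I)CCO | intermediate
8 | 3-iodobut-3-enal | C=C(I)CC=O | intermediate
9 | (R)-(−)-carvone, (5R)-2-methyl-5-(prop-1-en-2-yl)cyclohex-2-en-1-one | CC1=CC[C@H](CC1=O)C(C)=C | starting material
10 | lithium (3R)-6-methyl-3-(prop-1-en-2-yl)cyclohexa-1,5-dien-1-olate (kinetic carvone enolate) | CC1=CC[C@@H](C(C)=C)C=C1[O-].[Li+] | intermediate
11 | (5R,6R)-6-[(1S,2Z)-5-(tert-butyldimethylsilyloxy)-1-hydroxy-2-methylpent-2-en-1-yl]-2-methyl-5-(prop-1-en-2-yl)cyclohex-2-en-1-one | O[C@@H]([C@@H]1C(=O)C(C)=CC[C@H]1C(C)=C)/C(C)=C\CCO[Si](C)(C)C(C)(C)C | intermediate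
12 | (5R,6R)-6-[(S)-{(2R,3S)-3-[2-(tert-butyldimethylsilyloxy)ethyl]-2-methyloxiran-2-yl}(hydroxy)methyl]-2-methyl-5-(prop-1-en-2-yl)cyclohex-2-en-1-one | O[C@@H]([C@@H]1C(=O)C(C)=CC[C@H]1C(C)=C)[C@@]2(C)O[C@H]2CCO[Si](C)(C)C(C)(C)C | intermediate
13 | octanoic acid | CCCCCCCC(=O)O | starting material
14 | (3R,4R,5S)-1-(tert-butyldimethylsilyloxy)-4,5-dihydroxy-4-methyl-5-[(1R,6R)-3-methyl-2-oxo-6-(prop-1-en-2-yl)cyclohex-3-en-1-yl]pentan-3-yl octanoate | O[C@@H]([C@@H]1C(=O)C(C)=CC[C@H]1C(C)=C)[C@@](C)(O)[C@H](OC(=O)CCCCCCC)CCO[Si](C)(C)C(C)(C)C | intermediate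
15 | (3R,4S,5S)-1-(tert-butyldimethylsilyloxy)-4-hydroxy-4-methyl-5-[(1R,6R)-3-methyl-2-oxo-6-(prop-1-en-2-yl)cyclohex-3-en-1-yl]-5-(triethylsilyloxy)pentan-3-yl octanoate | CC[Si](CC)(CC)O[C@@H]([C@@H]1C(=O)C(C)=CC[C@H]1C(C)=C)[C@@](C)(O)[C@H](OC(=O)CCCCCCC)CCO[Si](C)(C)C(C)(C)C | intermediate
16 | oxepane enone: cyclohex-2-enone (C10=O, C11(Me)=C12) trans-fused at C1–C14 to the oxepane C1–C2(OSiEt3)–C3(Me)–O–C17H2–C15H(Me)–C14, with C3 bearing CH(O-octanoyl)CH2CH2OTBS; 1R,2S,3S,4R,14S,15R | CC[Si](CC)(CC)O[C@H]1[C@@H]2C(=O)C(C)=CC[C@H]2[C@@H](C)CO[C@@]1(C)[C@H](OC(=O)CCCCCCC)CCO[Si](C)(C)C(C)(C)C | intermediate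
17 | tosylhydrazone of 16 at C10; 1S,2S,3S,4R,14S,15R | CC[Si](CC)(CC)O[C@H]1[C@@H]2C(=NNS(=O)(=O)c3ccc(C)cc3)C(C)=CC[C@H]2[C@@H](C)CO[C@@]1(C)[C@H](OC(=O)CCCCCCC)CCO[Si](C)(C)C(C)(C)C | intermediate
18 | allylic diazene (C10–N=NH, C11=C12) from 17 | CC[Si](CC)(CC)O[C@H]1[C@@H]2C(N=N)C(C)=CC[C@H]2[C@@H](C)CO[C@@]1(C)[C@H](OC(=O)CCCCCCC)CCO[Si](C)(C)C(C)(C)C | intermediate
19 | transposed alkene: as 16 but C10H=C11(Me), C12H2 and no carbonyl; 1S,2S,3S,4R,14S,15R | CC[Si](CC)(CC)O[C@H]1[C@@H]2C=C(C)CC[C@H]2[C@@H](C)CO[C@@]1(C)[C@H](OC(=O)CCCCCCC)CCO[Si](C)(C)C(C)(C)C | intermediate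
20 | desilylated diol of 19 (C2–OH, C6–OH); 1S,2S,3R,4R,14S,15R | O[C@H]1[C@@H]2C=C(C)CC[C@H]2[C@@H](C)CO[C@@]1(C)[C@H](OC(=O)CCCCCCC)CCO | intermediate
21 | 6,7-seco iodo diol: cyclohexane/tetrahydrofuran/oxepane core of the target with 2-iodoallyl on C9, C11(Me)OH, and C4H(O-octanoyl)CH2CH2OH on C3; 1S,2S,3S,4R,9S,10R,11S,14S,15R | C=C(I)C[C@@H]2O[C@H]3[C@H]4[C@@H](CC[C@](C)(O)[C@H]42)[C@@H](C)CO[C@@]3(C)[C@H](OC(=O)CCCCCCC)CCO | intermediate
22 | 6,7-seco iodo aldehyde: 21 with C6 oxidised to CHO; same configuration | C=C(I)C[C@@H]2O[C@H]3[C@H]4[C@@H](CC[C@](C)(O)[C@H]42)[C@@H](C)CO[C@@]3(C)[C@H](OC(=O)CCCCCCC)CC=O | intermediate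
23 | CNP0398453.2: 2,9:3,17-diepoxyeunicell-7(19)-ene-4,6,11-triol 4-octanoate; 1S,2S,3S,4R,6R,9S,10R,11S,14S,15R | C=C1C[C@@H]2O[C@H]3[C@H]4[C@@H](CC[C@](C)(O)[C@H]42)[C@@H](C)CO[C@@]3(C)[C@H](OC(=O)CCCCCCC)C[C@H]1O | target

**Totals**
Total steps: 15. Longest linear sequence: 13 (steps 1–3, then 6–15).

**Three steps most likely to fail, with fallbacks**

Step 10 (new hydroetherification; the alkene may be too hard to oxidise, or C15 selectivity may be low). The fallback uses known chemistry, sets out from 15 and returns at 16. Rhodium-catalysed hydroboration of the isopropenyl group (catecholborane, RhCl(PPh3)3, THF; NaBO3 oxidation), which tolerates the s-trans enone, gives the primary alcohol (15R)-17-hydroxy compound F4 after separation from its C15 epimer. Tf2O with 2,6-lutidine at −78 → 0 °C then triflates the primary hydroxyl, and the C3 tertiary alcohol displaces the triflate to close the oxepane 16.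

Step 13 (hydrative Prins cascade; the C11 cation may lose a proton instead of taking water, or the β,γ-unsaturated aldehyde may isomerise). The fallback sets out from 19 and returns at 21. Compound 19 is condensed directly as its silyl ether with 4,4-diethoxybut-1-yne (TMSOTf, 2,6-di-tert-butyl-4-methylpyridine, CH2Cl2, −78 °C), accepting proton loss, to give the Δ11(12) alkynyl tricycle F5 with the C6 silyl ether intact. Mukaiyama hydration of its only alkene (Mn(dpm)3, PhSiH3, O2, i-PrOH, 0 °C) gives the C11 tertiary alcohol F6. B-iodo-9-BBN followed by AcOH converts the terminal alkyne into the 2-iodoalkene F7. HF·pyridine in THF then frees the C6 hydroxyl to give 21.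

Step 8 (titanium-mediated opening; possible attack at the tertiary carbon, acyl migration or retro-aldol). The fallback replaces epoxidation–inversion of the (Z)-series by syn-dihydroxylation of the (E)-series; it sets out from 1 (with enolate 10 from carvone 9) and returns at 14. Wittig reaction of 1 with 2-(triphenylphosphoranylidene)propanal (toluene, 80 °C) gives (2E)-5-[(tert-butyldimethylsilyl)oxy]-2-methylpent-2-enal F1. Its aldol reaction with 10 under the conditions of step 6 gives the (E)-aldol adduct F2. Hydroxyl-directed dihydroxylation (OsO4·TMEDA, CH2Cl2, −78 °C; then aqueous Na2SO3) adds both oxygens syn to the C2–OH to give the all-syn triol F3. Octanoyl chloride with 2,4,6-collidine at −78 °C acylates the less hindered secondary C4–OH to give 14.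

**Further compounds**
F1 | step 8 | (2E)-5-[(tert-butyldimethylsilyl)oxy]-2-methylpent-2-enal | O=C/C(C)=C/CCO[Si](C)(C)C(C)(C)C
F2 | step 8 | (5R,6R)-6-[(1S,2E)-5-(tert-butyldimethylsilyloxy)-1-hydroxy-2-methylpent-2-en-1-yl]-2-methyl-5-(prop-1-en-2-yl)cyclohex-2-en-1-one | O[C@@H]([C@@H]1C(=O)C(C)=CC[C@H]1C(C)=C)/C(C)=C/CCO[Si](C)(C)C(C)(C)C
F3 | step 8 | (5R,6R)-6-[(1S,2S,3R)-5-(tert-butyldimethylsilyloxy)-1,2,3-trihydroxy-2-methylpentyl]-2-methyl-5-(prop-1-en-2-yl)cyclohex-2-en-1-one | O[C@@H]([C@@H]1C(=O)C(C)=CC[C@H]1C(C)=C)[C@@](C)(O)[C@H](O)CCO[Si](C)(C)C(C)(C)C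
F4 | step 10 | (15R)-17-hydroxy compound: 15 with the isopropenyl group converted into (R)-CH(CH3)CH2OH | CC[Si](CC)(CC)O[C@@H]([C@@H]1C(=O)C(C)=CC[C@H]1[C@@H](C)CO)[C@@](C)(O)[C@H](OC(=O)CCCCCCC)CCO[Si](C)(C)C(C)(C)C
F5 | step 13 | Δ11(12) alkynyl tricycle: tetrahydrofuran/oxepane core with prop-2-ynyl on C9, C11=C12 alkene and C6–OTBS | C#CC[C@@H]2O[C@H]3[C@H]4[C@@H](CC=C(C)[C@H]42)[C@@H](C)CO[C@@]3(C)[C@H](OC(=O)CCCCCCC)CCO[Si](C)(C)C(C)(C)C
F6 | step 13 | (11S)-11-hydroxy alkynyl tricycle with C6–OTBS | C#CC[C@@H]2O[C@H]3[C@H]4[C@@H](CC[C@](C)(O)[C@H]42)[C@@H](C)CO[C@@]3(C)[C@H](OC(=O)CCCCCCC)CCO[Si](C)(C)C(C)(C)C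
F7 | step 13 | C6-O-TBS ether of 21 (2-iodoallyl on C9, C11–OH) | C=C(I)C[C@@H]2O[C@H]3[C@H]4[C@@H](CC[C@](C)(O)[C@H]42)[C@@H](C)CO[C@@]3(C)[C@H](OC(=O)CCCCCCC)CCO[Si](C)(C)C(C)(C)C
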